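## Structural features

The target is a cembrane-type diterpenoid alcohol: a single 14-membered carbocycle with three trisubstituted ring alkenes in a skipped 1,5,9 pattern, Z-C3=C4(Me), E-C7=C8(CH2OH) and E-C11=C12(Me). The only stereocentre is C1 (R). It carries a 6-methylhepta-1,5-dien-2-yl chain (C15 with an exocyclic methylene and a homoprenyl arm) and has no stereogenic neighbour, so no relay from an adjacent centre is possible. Fragile points are the primary allylic alcohol (ionisation, transposition) and the 1,5-diene array (acid- or cation-triggered transannular cyclisation, alkene migration). C1 is also fragile: it is allylic to C15=CH2 in the target and α to a carbonyl in every C15-oxo precursor, hence open to epimerisation under base. The difficulty is threefold: a lone stereocentre in a flexible macrocycle, one Z alkene among two E alkenes of the same substitution, and closure of a 14-membered ring without eroding either. The key step exploits the array C15–C1–C2–C3=C4. With C15 as a carboxyl carbon this is a γ,δ-unsaturated acid, the product pattern of a Claisen shift of a C4 tertiary vinyl carbinol ester. One event can therefore form C1–C2, set C1 and fix the C3=C4 geometry.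

## Logic of the disconnections

31 ⇒ 30. Only the O–Si bond at the C8 hydroxymethyl group is cut. The oxygen stays silylated through the base and organometallic steps. The forward step must cleave a primary allylic silyl ether without touching the triene.

30 ⇒ 29 ⇒ 26 + 28 (from 27) ⇒ 25. The C15=CH2 bond is cut (methylenation), then the C15–CH2 bond of the side chain (acyl substitution), then the amide is traced to the acid. This reduces C15 to a carboxyl carbon, which is what the key step delivers, so no carbon is wasted. The forward steps must stop at the ketone and must methylenate without base, because C1 in 29 is an enolisable α-stereocentre.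

25 ⇒ 24 ⇒ 23 ⇒ 22. C1–C2 is cut, C4–O is re-formed and the alkene moves from C3=C4 to the vinyl group C2=C3. The stereocentre C1 is exchanged for a tertiary carbinol centre available from the chiral pool, and the carbocycle becomes a lactone that can be assembled by esterification plus olefination. The forward step needs one ketene acetal geometry and a chair that the C5–C14 tether can bridge on one face only.

22 ⇒ 21 ⇒ 20. The O–Si bond is cut and the C8 hydroxymethyl group is traced to an ester. The enoate is the direct product of ring closure but would be deprotonated at its γ-positions by the amide base of the key step, so it is reduced and silylated first. The hydride must distinguish the conjugated ethyl ester from the ring lactone.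

20 ⇒ 19. C7=C8 is cut as an intramolecular Horner–Wadsworth–Emmons olefination. This opens the macrocycle at its only conjugated alkene, while the two halves stay joined through the tertiary ester. The forward step needs high dilution and E selectivity (ester trans to C6).

19 ⇒ 18 ⇒ 17 ⇒ 14 + 15 (via 16). C7 is traced from aldehyde to alcohol to silyl ether, and C8–C9 is cut as an alkylation. This makes 15 the two-carbon source of C8 and its ester carbon. The forward alkylation must be a clean SN2 reaction on a primary iodide beside a hindered ester.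

14 ⇒ 13 (from 4) + 12 (from 11). The ester C15–O bond is cut. Acylating a preformed tertiary alkoxide with an acid chloride is the convergent and non-ionising way to esterify a tertiary allylic alcohol. The forward step must avoid any acid that could ionise C4–O.

4 ⇒ 3 ⇒ 2 ⇒ 1. C7 is traced to the trisubstituted alkene carbon of 1. Compound 1 supplies C2–C7, the C4 methyl and the (S)-carbinol. Ozone must take the trisubstituted alkene and spare the vinyl group, and the cleavage must precede coupling because 11 carries another trisubstituted alkene.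

11 ⇒ 10 ⇒ 9 ⇒ 8 ⇒ 7 ⇒ 6 ⇒ 5. C9–C10 is cut (epoxide opening) and C12–CH3 is cut (syn carbometalation of a terminal alkyne). C15 goes back from acid to silyl ether and C9 from iodide to alcohol. E-C11=C12 is fixed by mechanism and the two chain ends are differentiated from the start. The forward step needs selective alkenyl transfer from aluminium to the epoxide.

## Other disconnections considered

Alternative 1: The cut is C9–C10, read as an intramolecular SN2′ alkylation.
- Forward step: the acyclic acetate A1, which already holds (R)-C1 and a C10 phenylsulfonyl group, would be deprotonated at C10. The sulfone carbanion would add to the C9 methylene with loss of acetate, giving the 14-membered ester A2 and forming C7=C8 in the same event.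
- In its favour: soft-carbanion macrocyclisations are forgiving, the ring and the trisubstituted enoate arise together, and the full side chain is already on C1. Only desulfonylation and ester reduction would remain, two operations against four after step 14. On endgame length it is the better plan.
- Against it here: the step creates no stereochemistry. C1 and Z-C3=C4 must both be built into A1 by separate asymmetric and Z-selective chemistry. The C7=C8 geometry is left to the addition–elimination. Reductive removal of an allylic sulfone at C10 tends to shift or isomerise C11=C12.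
- Comparison: both plans close the same ring at high dilution and are equal on that point. The chosen plan lets the ring-forming event set C1 and Z-C3=C4 from one chiral-pool centre. The shorter endgame of Alternative 1 is offset by a longer linear route to A1.

Alternative 2: The cut removes both C1–C14 and C1–C15 and leaves the ring open.
- Forward step: carbamate A3 would be lithiated with s-BuLi/sparteine and captured by boronic ester A4, and a 1,2-metallate shift would form C1–C14. Addition of alkenyllithium A5, then I2 and NaOMe, would form C1–C15 and give A6.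
- In its favour: C1 is set by reagent control, independent of any macrocyclic transition state, and either enantiomer is available by choice of diamine. On reliability of the stereocentre it is the better plan. Two bonds to C1 form in one flask and the side chain arrives complete.
- Against it here: A6 is acyclic and lacks C8. Inserting C8 and closing the ring (most plausibly the olefination of step 11, with acetal hydrolysis and ester reduction) all remain. A3 needs its own source of a Z-trisubstituted alkene. The sequence is cryogenic and uses a stoichiometric chiral diamine.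
- Comparison: it solves the stereocentre but not the ring, whereas the chosen plan solves both in step 14. Three multi-step fragments make a lower step count unlikely. The two plans are equal in needing no auxiliary removal.

Alternative 3: The cut is C12–C13, an sp2–sp3 bond.
- Forward step: the redox-active ester A7 would be reduced at the cathode with a divalent nickel precatalyst such as NiBr2·glyme and a bipyridine ligand. The C13 radical released with CO2 would couple with the alkenyl iodide and close the ring to A8, which is identical with 30.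
- In its favour: it arrives one deprotection from the target, the best endgame of all four plans. The alkenyl iodide geometry is retained, so E-C11=C12 is not at risk. No strong base is used and C1 cannot epimerise at that stage.
- Against it here: the C13 radical is a hex-5-enyl radical with respect to C3=C4 (C13–C14–C1–C2–C3=C4). A 5-exo cyclisation would compete with capture at nickel, most of all at the dilution a 14-membered closure needs. The linear A7 must already contain C1 and all three alkenes. Macrocyclic use of this coupling at this ring size is little charted.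
- Comparison: the ring closure carries no stereochemical burden, and on that point it is the equal of Alternative 1 and safer than step 14. The radical liability and the long linear precursor outweigh this here.

Key step: step 14

Assumption: (S)-(+)-linalool 1 is taken as the commercial coriander-derived material, with its enantiomeric purity checked and if necessary upgraded, because the ee of 1 caps the ee of 31.

Remarks on the design:
- Lactone 22 and acid 25 are both 14-membered. O and C15 leave the ring while C2 and C3 enter it, so step 14 is a lactone-to-carbocycle ring transposition and not a contraction in size.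
- The free γ-hydroxy aldehyde from 1 closes to lactol 2 and cannot be kept as an open-chain acetal beside a free tertiary hydroxyl. C7 is therefore carried as a silyl ether at the alcohol level.
- The C9–C15 acid is built from 5 by carboalumination. An isoprenoid C10 unit would supply E-C11=C12 but is one carbon short at each end.
- DMPU replaces HMPA as the dipolar cosolvent in step 14.

## Route

Step 1
Reactants: 1 (S)-linalool
Product: 3 (4S)-4-methylhex-5-ene-1,4-diol, via lactol 2 (not isolated)
Conditions: O3, CH2Cl2/MeOH 4:1, −78 °C (Sudan red 7B end point); NaBH4, −78 °C → rt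
Reagents that add atoms: ozone, O=[O+][O-]
Why: Ozonolysis takes the electron-rich trisubstituted alkene far faster than the vinyl group; the γ-hydroxy aldehyde closes to lactol 2, which NaBH4 reduces through its open form to diol 3. The carbinol stereocentre is not touched.

Step 2
Reactants: 3 (4S)-4-methylhex-5-ene-1,4-diol
Product: 4 (3S)-6-[(tert-butyldimethylsilyl)oxy]-3-methylhex-1-en-3-ol
Conditions: TBSCl (1.05 equiv), imidazole, CH2Cl2, 0 °C
Reagents that add atoms: tert-butyldimethylsilyl chloride, CC(C)(C)[Si](C)(C)Cl
Why: Silyl ether formation is much faster at the primary hydroxyl than at the hindered tertiary allylic one, so C7 is masked and the tertiary hydroxyl stays free for acylation.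

Step 3
Reactants: 5 hex-5-yn-1-ol
Product: 6 tert-butyl(hex-5-yn-1-yloxy)dimethylsilane
Conditions: TBSCl, imidazole, CH2Cl2, rt
Reagents that add atoms: tert-butyldimethylsilyl chloride, CC(C)(C)[Si](C)(C)Cl
Why: Standard silyl ether formation; it keeps the future C15 oxygen inert to AlMe3 and differentiates the two chain ends from the outset.

Step 4
Reactants: 6 tert-butyl(hex-5-yn-1-yloxy)dimethylsilane
Product: 9 (3E)-8-[(tert-butyldimethylsilyl)oxy]-4-methyloct-3-en-1-ol, via alkenylalane 7 (not isolated), via lithium alanate 8 (not isolated)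
Conditions: AlMe3 (2.5 equiv), Cp2ZrCl2 (0.25 equiv), CH2Cl2, 0 °C → rt; evaporate, THF/hexane; n-BuLi (1.0 equiv), −78 → 0 °C; oxirane (3 equiv), −78 °C → rt; aq. NH4Cl/KNaC4H4O6
Reagents that add atoms: trimethylaluminium, C[Al](C)C; oxirane, C1CO1
Why: Zirconium-catalysed syn carboalumination (Negishi carboalumination) puts Me on the internal and Al on the terminal alkyne carbon, so E-C11=C12 is fixed by mechanism. The butyl ate complex 8 then transfers its alkenyl group to oxirane with retention, adding C10 and C9.

Step 5
Reactants: 9 (3E)-8-[(tert-butyldimethylsilyl)oxy]-4-methyloct-3-en-1-ol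
Product: 10 tert-butyl{[(5E)-8-iodo-5-methyloct-5-en-1-yl]oxy}dimethylsilane
Conditions: I2, PPh3, imidazole, CH2Cl2, 0 °C → rt
Reagents that add atoms: iodine, II
Why: Appel-type iodination displaces the oxyphosphonium of the primary homoallylic alcohol by SN2; the silyl ether and the alkene are inert under the imidazole-buffered conditions.

Step 6
Reactants: 10 tert-butyl{[(5E)-8-iodo-5-methyloct-5-en-1-yl]oxy}dimethylsilane
Product: 11 (5E)-8-iodo-5-methyloct-5-enoic acid
Conditions: CrO3, H2SO4, H2O, acetone, 0 °C (Jones oxidation)
Reagents that add atoms: water, O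
Why: The aqueous acid of the Jones reagent cleaves the primary silyl ether and chromic acid oxidises the freed alcohol through the aldehyde hydrate to the acid in one pot. The primary iodide and the trisubstituted alkene should tolerate the short, cold exposure.

Step 7
Reactants: 11 (5E)-8-iodo-5-methyloct-5-enoic acid; 4 (3S)-6-[(tert-butyldimethylsilyl)oxy]-3-methylhex-1-en-3-ol
Product: 14 (3S)-6-[(tert-butyldimethylsilyl)oxy]-3-methylhex-1-en-3-yl (5E)-8-iodo-5-methyloct-5-enoate, via acid chloride 12 (not isolated), via lithium alkoxide 13 (not isolated)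
Conditions: 11, (COCl)2, DMF (cat.), CH2Cl2, 0 °C → rt, concentrate; 4, n-BuLi, THF, −78 °C; add 12, −78 → 0 °C
Reagents that add atoms: none
Why: Acylation of a preformed lithium tert-alkoxide by an acid chloride is the dependable esterification of a tertiary allylic alcohol, because the medium stays basic and the C4–O bond is never ionised. The C4 configuration is therefore retained.

Step 8
Reactants: 14 (3S)-6-[(tert-butyldimethylsilyl)oxy]-3-methylhex-1-en-3-yl (5E)-8-iodo-5-methyloct-5-enoate; 15 triethyl phosphonoacetate
Product: 17 1-ethyl 10-[(3S)-6-[(tert-butyldimethylsilyl)oxy]-3-methylhex-1-en-3-yl] (5E)-2-(diethoxyphosphoryl)-6-methyldec-5-enedioate (both C2 epimers), via sodium phosphonoacetate 16 (not isolated)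
Conditions: 15 (2.5 equiv), NaH (2.2 equiv), DMF, 0 °C; 14, 55 °C
Reagents that add atoms: none
Why: SN2 C-alkylation of the soft phosphonoacetate carbanion by the primary iodide installs C8 with its phosphonate and ester; excess nucleophile suppresses dialkylation and the hindered tertiary ester is not attacked. The new C8 centre forms as both epimers and is destroyed in step 11.

Step 9
Reactants: 17 1-ethyl 10-[(3S)-6-[(tert-butyldimethylsilyl)oxy]-3-methylhex-1-en-3-yl] (5E)-2-(diethoxyphosphoryl)-6-methyldec-5-enedioate
Product: 18 1-ethyl 10-[(3S)-6-hydroxy-3-methylhex-1-en-3-yl] (5E)-2-(diethoxyphosphoryl)-6-methyldec-5-enedioate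
Conditions: HF·pyridine, pyridine, THF, 0 °C → rt
Reagents that add atoms: none
Why: Buffered fluoride desilylation frees the primary alcohol without touching the tertiary allylic ester or the phosphonate.

Step 10
Reactants: 18 1-ethyl 10-[(3S)-6-hydroxy-3-methylhex-1-en-3-yl] (5E)-2-(diethoxyphosphoryl)-6-methyldec-5-enedioate
Product: 19 1-ethyl 10-[(3S)-3-methyl-6-oxohex-1-en-3-yl] (5E)-2-(diethoxyphosphoryl)-6-methyldec-5-enedioate
Conditions: Dess–Martin periodinane, NaHCO3, CH2Cl2, 0 °C → rt
Reagents that add atoms: none
Why: Dess–Martin oxidation gives the aldehyde under buffered, near-neutral conditions, so the acidic phosphonoacetate C–H is not engaged. The aldehyde cannot close to a lactol because the tertiary oxygen is now acylated.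

Step 11
Reactants: 19 1-ethyl 10-[(3S)-3-methyl-6-oxohex-1-en-3-yl] (5E)-2-(diethoxyphosphoryl)-6-methyldec-5-enedioate
Product: 20 ethyl (6E,10E,14S)-14-ethenyl-6,14-dimethyl-2-oxo-1-oxacyclotetradeca-6,10-diene-10-carboxylate
Conditions: LiCl (10 equiv), DBU (5 equiv), MeCN, rt; 19 added over 12 h to 1 mM
Reagents that add atoms: none
Why: Intramolecular Horner–Wadsworth–Emmons olefination under Masamune–Roush conditions: the lithium-chelated phosphonate is deprotonated by the amidine and adds to the aldehyde at high dilution, closing the 14-membered lactone at C7=C8. Reversible addition and elimination through the less crowded oxaphosphetane should place the ester trans to C6 (E enoate, C6 and C9 cis).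

Step 12
Reactants: 20 ethyl (6E,10E,14S)-14-ethenyl-6,14-dimethyl-2-oxo-1-oxacyclotetradeca-6,10-diene-10-carboxylate
Product: 21 (6E,10E,14S)-14-ethenyl-10-(hydroxymethyl)-6,14-dimethyl-1-oxacyclotetradeca-6,10-dien-2-one
Conditions: iBu2AlH (2.3 equiv), CH2Cl2, −78 °C, 1 h; aq. KNaC4H4O6
Reagents that add atoms: none
Why: iBu2AlH gives 1,2-reduction of the conjugated ethyl ester to the allylic alcohol at −78 °C. The ring lactone is an ester of a tertiary alcohol, shielded like a tert-butyl ester, and should react much more slowly.

Step 13
Reactants: 21 (6E,10E,14S)-14-ethenyl-10-(hydroxymethyl)-6,14-dimethyl-1-oxacyclotetradeca-6,10-dien-2-one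
Product: 22 (6E,10E,14S)-10-{[(tert-butyldimethylsilyl)oxy]methyl}-14-ethenyl-6,14-dimethyl-1-oxacyclotetradeca-6,10-dien-2-one
Conditions: TBSCl, imidazole, CH2Cl2, rt
Reagents that add atoms: tert-butyldimethylsilyl chloride, CC(C)(C)[Si](C)(C)Cl
Why: Silyl ether formation protects the allylic alcohol against the amide base of step 14 and the organometallic reagents of steps 16 and 17.

Step 14
Reactants: 22 (6E,10E,14S)-10-{[(tert-butyldimethylsilyl)oxy]methyl}-14-ethenyl-6,14-dimethyl-1-oxacyclotetradeca-6,10-dien-2-one
Product: 25 (1R,3Z,7E,11E)-8-{[(tert-butyldimethylsilyl)oxy]methyl}-4,12-dimethylcyclotetradeca-3,7,11-triene-1-carboxylic acid, via silyl ketene acetal 23 (not isolated), via trimethylsilyl ester 24 (not isolated)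
Conditions: LiN(iPr)2 (1.5 equiv), THF/DMPU 3:1, −78 °C; Me3SiCl/Et3N (3 equiv) after 5 min; → rt, then 55 °C, 3 h; aq. citric acid
Reagents that add atoms: none
Why: LiN(iPr)2 in THF/DMPU removes a C1 proton of 22 through the open, solvent-separated transition state that places C14 cis to the enolate oxygen, and Me3SiCl traps this as the (Z)-ketene acetal 23 (C14 trans to the ring oxygen). On warming, 23 undergoes a concerted suprafacial [3,3] sigmatropic shift (Ireland–Claisen rearrangement): C1 bonds to the vinyl terminus C2 while C4–O breaks and C3=C4 appears, giving silyl ester 24 and, after mild acid, 25. The closest known reaction type is the Ireland–Claisen rearrangement of lactone-derived silyl ketene acetals into carbocycles. The 14-membered carbocycle closes by this pericyclic transposition and not by an exo or endo attack: the six-membered chair array is bridged across its 1,4-positions (C1 and C4) by the C5–C14 tether, the lactone opens as the carbocycle forms, and the ring size stays at 14. The ten-atom tether should only span an equatorial bond on C1 and an axial bond on C4 on the same face, so with C14 equatorial (fixed by the ketene acetal geometry) C5 must be axial and ends cis to C2, which is the Z alkene. The new stereocentre C1 is controlled by the (S)-C4 carbinol: in that chair C1–C2 forms on the vinyl face from which C4–O departs, and this 1,4-transfer gives (R)-C1. The step needs one ketene acetal geometry, chair over boat and a single bridging mode; the cosolvent secures the first and the short tether the other two. A leak in ketene acetal geometry should pass through the other same-face chair and give the E-C3=C4 isomer with the same (R)-C1, a separable diastereomer and not the enantiomer.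

Step 15
Reactants: 25 (1R,3Z,7E,11E)-8-{[(tert-butyldimethylsilyl)oxy]methyl}-4,12-dimethylcyclotetradeca-3,7,11-triene-1-carboxylic acid
Product: 26 (1R,3Z,7E,11E)-8-{[(tert-butyldimethylsilyl)oxy]methyl}-N-methoxy-N,4,12-trimethylcyclotetradeca-3,7,11-triene-1-carboxamide
Conditions: MeNH(OMe)·HCl, EDC·HCl, HOBt, iPr2NEt, CH2Cl2, 0 °C → rt
Reagents that add atoms: N,O-dimethylhydroxylamine hydrochloride, CNOC.Cl
Why: Carbodiimide amide coupling converts the acid into the N-methoxy-N-methylamide; an α-branched alkanoic acid has no low-energy racemisation path under these conditions, so C1 is preserved.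

Step 16
Reactants: 26 (1R,3Z,7E,11E)-8-{[(tert-butyldimethylsilyl)oxy]methyl}-N-methoxy-N,4,12-trimethylcyclotetradeca-3,7,11-triene-1-carboxamide; 27 5-bromo-2-methylpent-2-ene
Product: 29 1-[(1R,3Z,7E,11E)-8-{[(tert-butyldimethylsilyl)oxy]methyl}-4,12-dimethylcyclotetradeca-3,7,11-trien-1-yl]-5-methylhex-4-en-1-one, via Grignard reagent 28 (not isolated)
Conditions: 27, Mg, THF, rt (3 equiv of 28); 26, THF, 0 °C; aq. NH4Cl
Reagents that add atoms: none
Why: Weinreb ketone synthesis: the Grignard reagent adds once because the magnesium-chelated tetrahedral intermediate survives until the quench. Addition at 0 °C should outrun enolisation, so C1 is kept.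

Step 17
Reactants: 29 1-[(1R,3Z,7E,11E)-8-{[(tert-butyldimethylsilyl)oxy]methyl}-4,12-dimethylcyclotetradeca-3,7,11-trien-1-yl]-5-methylhex-4-en-1-one
Product: 30 (1R,3Z,7E,11E)-8-{[(tert-butyldimethylsilyl)oxy]methyl}-4,12-dimethyl-1-(6-methylhepta-1,5-dien-2-yl)cyclotetradeca-3,7,11-triene
Conditions: Cp2TiMe2 (3 equiv), toluene, 70 °C, dark
Reagents that add atoms: dimethyltitanocene, [CH3-].[CH3-].[Ti+4].[cH-]1cccc1.[cH-]1cccc1
Why: Petasis olefination: heating Cp2TiMe2 generates Cp2Ti=CH2, which methylenates the ketone by [2+2] cycloaddition and cycloreversion. The reagent is non-basic, so the α-stereocentre C1 is not enolised, and the trisubstituted alkenes are too hindered to react.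

Step 18
Reactants: 30 (1R,3Z,7E,11E)-8-{[(tert-butyldimethylsilyl)oxy]methyl}-4,12-dimethyl-1-(6-methylhepta-1,5-dien-2-yl)cyclotetradeca-3,7,11-triene
Product: 31 (1R,3Z,7E,11E)-8-(hydroxymethyl)-4,12-dimethyl-1-(6-methylhepta-1,5-dien-2-yl)cyclotetradeca-3,7,11-triene
Conditions: Bu4NF, THF, 0 °C → rt
Reagents that add atoms: none
Why: Fluoride desilylation cleaves the Si–O bond of the primary allylic silyl ether; nothing else in the hydrocarbon triene responds to Bu4NF.

## Compound list

1 | (S)-linalool, (3S)-3,7-dimethylocta-1,6-dien-3-ol | C=C[C@@](C)(O)CCC=C(C)C | starting material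
2 | (5S)-5-ethenyl-5-methyloxolan-2-ol (lactol, both anomers) | C=C[C@@](C)(O1)CCC1O | intermediate
3 | (4S)-4-methylhex-5-ene-1,4-diol | C=C[C@@](C)(O)CCCO | intermediate
4 | (3S)-6-[(tert-butyldimethylsilyl)oxy]-3-methylhex-1-en-3-ol | C=C[C@@](C)(O)CCCO[Si](C)(C)C(C)(C)C | intermediate
5 | hex-5-yn-1-ol | C#CCCCCO | starting material
6 | tert-butyl(hex-5-yn-1-yloxy)dimethylsilane | C#CCCCCO[Si](C)(C)C(C)(C)C | intermediate
7 | [(1E)-6-[(tert-butyldimethylsilyl)oxy]-2-methylhex-1-en-1-yl]dimethylalane | C[Al](C)/C=C(\C)CCCCO[Si](C)(C)C(C)(C)C | intermediate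
8 | lithium butyl[(1E)-6-[(tert-butyldimethylsilyl)oxy]-2-methylhex-1-en-1-yl]dimethylalanate | [Li+].CCCC[Al-](C)(C)/C=C(\C)CCCCO[Si](C)(C)C(C)(C)C | intermediate
9 | (3E)-8-[(tert-butyldimethylsilyl)oxy]-4-methyloct-3-en-1-ol | OCC/C=C(\C)CCCCO[Si](C)(C)C(C)(C)C | intermediate
10 | tert-butyl{[(5E)-8-iodo-5-methyloct-5-en-1-yl]oxy}dimethylsilane | ICC/C=C(\C)CCCCO[Si](C)(C)C(C)(C)C | intermediate
11 | (5E)-8-iodo-5-methyloct-5-enoic acid | ICC/C=C(\C)CCCC(=O)O | intermediate
12 | (5E)-8-iodo-5-methyloct-5-enoyl chloride | ICC/C=C(\C)CCCC(=O)Cl | intermediate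
13 | lithium (3S)-6-[(tert-butyldimethylsilyl)oxy]-3-methylhex-1-en-3-olate | [Li+].C=C[C@@](C)([O-])CCCO[Si](C)(C)C(C)(C)C | intermediate
14 | (3S)-6-[(tert-butyldimethylsilyl)oxy]-3-methylhex-1-en-3-yl (5E)-8-iodo-5-methyloct-5-enoate | C=C[C@@](C)(OC(=O)CCC/C(C)=C/CCI)CCCO[Si](C)(C)C(C)(C)C | intermediate
15 | triethyl phosphonoacetate | CCOC(=O)CP(=O)(OCC)OCC | starting material
16 | sodium salt of triethyl phosphonoacetate | [Na+].CCOC(=O)[CH-]P(=O)(OCC)OCC | intermediate
17 | 1-ethyl 10-[(3S)-6-[(tert-butyldimethylsilyl)oxy]-3-methylhex-1-en-3-yl] (5E)-2-(diethoxyphosphoryl)-6-methyldec-5-enedioate (both C2 epimers) | C=C[C@@](C)(OC(=O)CCC/C(C)=C/CCC(C(=O)OCC)P(=O)(OCC)OCC)CCCO[Si](C)(C)C(C)(C)C | intermediate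
18 | 1-ethyl 10-[(3S)-6-hydroxy-3-methylhex-1-en-3-yl] (5E)-2-(diethoxyphosphoryl)-6-methyldec-5-enedioate (both C2 epimers) | C=C[C@@](C)(OC(=O)CCC/C(C)=C/CCC(C(=O)OCC)P(=O)(OCC)OCC)CCCO | intermediate
19 | 1-ethyl 10-[(3S)-3-methyl-6-oxohex-1-en-3-yl] (5E)-2-(diethoxyphosphoryl)-6-methyldec-5-enedioate (both C2 epimers) | C=C[C@@](C)(OC(=O)CCC/C(C)=C/CCC(C(=O)OCC)P(=O)(OCC)OCC)CCC=O | intermediate
20 | ethyl (6E,10E,14S)-14-ethenyl-6,14-dimethyl-2-oxo-1-oxacyclotetradeca-6,10-diene-10-carboxylate | O=C1O[C@](C)(C=C)CC/C=C(/C(=O)OCC)CC/C=C(\C)CCC1 | intermediate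
21 | (6E,10E,14S)-14-ethenyl-10-(hydroxymethyl)-6,14-dimethyl-1-oxacyclotetradeca-6,10-dien-2-one | O=C1O[C@](C)(C=C)CC/C=C(/CO)CC/C=C(\C)CCC1 | intermediate
22 | (6E,10E,14S)-10-{[(tert-butyldimethylsilyl)oxy]methyl}-14-ethenyl-6,14-dimethyl-1-oxacyclotetradeca-6,10-dien-2-one | O=C1O[C@](C)(C=C)CC/C=C(/CO[Si](C)(C)C(C)(C)C)CC/C=C(\C)CCC1 | intermediate
23 | (2Z,6E,10E,14S)-10-{[(tert-butyldimethylsilyl)oxy]methyl}-14-ethenyl-6,14-dimethyl-2-[(trimethylsilyl)oxy]-1-oxacyclotetradeca-2,6,10-triene | C[Si](C)(C)O/C1=C\CC/C(C)=C/CC/C(CO[Si](C)(C)C(C)(C)C)=C\CC[C@@](C)(C=C)O1 | intermediate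
24 | trimethylsilyl (1R,3Z,7E,11E)-8-{[(tert-butyldimethylsilyl)oxy]methyl}-4,12-dimethylcyclotetradeca-3,7,11-triene-1-carboxylate | C[Si](C)(C)OC(=O)[C@H]1C/C=C(/C)CC/C=C(/CO[Si](C)(C)C(C)(C)C)CC/C=C(\C)CC1 | intermediate
25 | (1R,3Z,7E,11E)-8-{[(tert-butyldimethylsilyl)oxy]methyl}-4,12-dimethylcyclotetradeca-3,7,11-triene-1-carboxylic acid | OC(=O)[C@H]1C/C=C(/C)CC/C=C(/CO[Si](C)(C)C(C)(C)C)CC/C=C(\C)CC1 | intermediate
26 | (1R,3Z,7E,11E)-8-{[(tert-butyldimethylsilyl)oxy]methyl}-N-methoxy-N,4,12-trimethylcyclotetradeca-3,7,11-triene-1-carboxamide | CON(C)C(=O)[C@H]1C/C=C(/C)CC/C=C(/CO[Si](C)(C)C(C)(C)C)CC/C=C(\C)CC1 | intermediate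
27 | 5-bromo-2-methylpent-2-ene | CC(C)=CCCBr | starting material
28 | (4-methylpent-3-en-1-yl)magnesium bromide | CC(C)=CCC[Mg]Br | intermediate
29 | 1-[(1R,3Z,7E,11E)-8-{[(tert-butyldimethylsilyl)oxy]methyl}-4,12-dimethylcyclotetradeca-3,7,11-trien-1-yl]-5-methylhex-4-en-1-one | CC(C)=CCCC(=O)[C@H]1C/C=C(/C)CC/C=C(/CO[Si](C)(C)C(C)(C)C)CC/C=C(\C)CC1 | intermediate
30 | (1R,3Z,7E,11E)-8-{[(tert-butyldimethylsilyl)oxy]methyl}-4,12-dimethyl-1-(6-methylhepta-1,5-dien-2-yl)cyclotetradeca-3,7,11-triene | C=C(CCC=C(C)C)[C@H]1C/C=C(/C)CC/C=C(/CO[Si](C)(C)C(C)(C)C)CC/C=C(\C)CC1 | intermediate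
31 | (1R,3Z,7E,11E)-8-(hydroxymethyl)-4,12-dimethyl-1-(6-methylhepta-1,5-dien-2-yl)cyclotetradeca-3,7,11-triene (CNP0237384.1) | C=C(CCC=C(C)C)[C@H]1C/C=C(/C)CC/C=C(/CO)CC/C=C(\C)CC1 | target

## Step count and least certain steps

Total: 18 steps. Longest linear sequence: 16 steps (5 → 31 through steps 3 to 18). The branch from 1 runs 14 steps (steps 1, 2 and 7 to 18).

**Step 14 (key step).**
- Most likely failure: loss of geometric control in the ring-bound rearrangement. Imperfect ketene acetal geometry, or escape through a boat or the opposite-face chair, would change the C3=C4 geometry or C1, and in the last case both. The ten-atom tether has not been tested for how strictly it enforces one bridging mode with a tertiary carbinol. Competing C-silylation or self-condensation of the lactone enolate would lower conversion.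

**Step 11.**
- Most likely failure: oligomerisation competing with ring closure, and erosion of E selectivity because the α-branched phosphonate is less acidic and adds less reversibly than an unsubstituted one.
- Fallback: switch from the phosphonate carbanion to a stabilised phosphorane, whose α-alkyl members are reliably E-selective; it sets out from 14 and returns at 20.
- Ethyl (triphenylphosphoranylidene)acetate (2.2 equiv, MeCN, reflux) would be C-alkylated by the iodide and transylidated to phosphorane F1.
- HF·pyridine followed by aqueous NaBF4 would give the hydroxy phosphonium tetrafluoroborate F2, with the ylide masked by protonation.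
- Dess–Martin periodinane would give the aldehyde salt F3. Slow addition of F3 to iPr2NEt in refluxing CH2Cl2 at high dilution would release the ylide for an intramolecular Wittig closure to 20.

**Step 12.**
- Most likely failure: over-reduction. Hydride could also attack the ring lactone and open it, or reduce the enoate in a conjugate sense, since the selectivity rests only on the steric shielding of the tertiary alkoxy carbon.
- Fallback: replace direct hydride reduction by hydrolysis and activated reduction; it sets out from 20 and returns at 21.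
- LiOH in aqueous THF/MeOH should saponify the ethyl ester in preference to the tert-alkyl lactone and give the acid F4.
- Isobutyl chloroformate and N-methylmorpholine at −15 °C would give the mixed anhydride F5, which NaBH4 in aqueous THF reduces to 21 without touching the lactone.

**Step 4.**
- Most likely failure: inefficient alkenyl transfer from the alanate to oxirane, with butyl or methyl transfer or Lewis-acid opening of the epoxide taking over.
- Fallback: go through an isolated alkenyl iodide and an alkenyllithium; it sets out from 6 and returns at 9.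
- The same carboalumination quenched with I2 would give tert-butyl{[(5E)-6-iodo-5-methylhex-5-en-1-yl]oxy}dimethylsilane F6.
- t-BuLi (2.1 equiv, Et2O, −78 °C) would give the alkenyllithium F7 with retention, and oxirane with BF3·OEt2 at −78 °C would give 9.

## Further compounds

F1 | step 11 | (3S)-6-[(tert-butyldimethylsilyl)oxy]-3-methylhex-1-en-3-yl (5E)-10-ethoxy-5-methyl-10-oxo-9-(triphenylphosphoranylidene)dec-5-enoate | C=C[C@@](C)(OC(=O)CCC/C(C)=C/CCC(C(=O)OCC)=P(c1ccccc1)(c1ccccc1)c1ccccc1)CCCO[Si](C)(C)C(C)(C)C
F2 | step 11 | [(5E)-1-ethoxy-10-{[(3S)-6-hydroxy-3-methylhex-1-en-3-yl]oxy}-6-methyl-1,10-dioxodec-5-en-2-yl]triphenylphosphonium tetrafluoroborate (both C2 epimers) | C=C[C@@](C)(OC(=O)CCC/C(C)=C/CCC(C(=O)OCC)[P+](c1ccccc1)(c1ccccc1)c1ccccc1)CCCO.F[B-](F)(F)F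
F3 | step 11 | [(5E)-1-ethoxy-6-methyl-10-{[(3S)-3-methyl-6-oxohex-1-en-3-yl]oxy}-1,10-dioxodec-5-en-2-yl]triphenylphosphonium tetrafluoroborate (both C2 epimers) | C=C[C@@](C)(OC(=O)CCC/C(C)=C/CCC(C(=O)OCC)[P+](c1ccccc1)(c1ccccc1)c1ccccc1)CCC=O.F[B-](F)(F)F
F4 | step 12 | (6E,10E,14S)-14-ethenyl-6,14-dimethyl-2-oxo-1-oxacyclotetradeca-6,10-diene-10-carboxylic acid | O=C1O[C@](C)(C=C)CC/C=C(/C(=O)O)CC/C=C(\C)CCC1
F5 | step 12 | (6E,10E,14S)-14-ethenyl-6,14-dimethyl-2-oxo-1-oxacyclotetradeca-6,10-diene-10-carboxylic 2-methylpropyl carbonic anhydride | O=C1O[C@](C)(C=C)CC/C=C(/C(=O)OC(=O)OCC(C)C)CC/C=C(\C)CCC1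
F6 | step 4 | tert-butyl{[(5E)-6-iodo-5-methylhex-5-en-1-yl]oxy}dimethylsilane | I/C=C(\C)CCCCO[Si](C)(C)C(C)(C)C
F7 | step 4 | [(1E)-6-[(tert-butyldimethylsilyl)oxy]-2-methylhex-1-en-1-yl]lithium | [Li]/C=C(\C)CCCCO[Si](C)(C)C(C)(C)C
A1 | alternative 1 | methyl (6Z,9R,12E)-3-acetoxy-6,12-dimethyl-2-methylidene-9-(6-methylhepta-1,5-dien-2-yl)-14-(phenylsulfonyl)tetradeca-6,12-dienoate (both C3 epimers) | C=C(CCC=C(C)C)[C@@H](C/C=C(/C)CCC(OC(C)=O)C(=C)C(=O)OC)CC/C(C)=C/CS(=O)(=O)c1ccccc1
A2 | alternative 1 | methyl (1R,3Z,7E,11E)-4,12-dimethyl-1-(6-methylhepta-1,5-dien-2-yl)-10-(phenylsulfonyl)cyclotetradeca-3,7,11-triene-8-carboxylate (both C10 epimers) | C=C(CCC=C(C)C)[C@H]1C/C=C(/C)CC/C=C(/C(=O)OC)CC(S(=O)(=O)c2ccccc2)/C=C(\C)CC1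
A3 | alternative 2 | (3Z)-7,7-dimethoxy-4-methylhept-3-en-1-yl N,N-diisopropylcarbamate | CC(C)N(C(C)C)C(=O)OCC/C=C(/C)CCC(OC)OC
A4 | alternative 2 | 2-[(3E)-6-[(tert-butyldimethylsilyl)oxy]-3-methylhex-3-en-1-yl]-4,4,5,5-tetramethyl-1,3,2-dioxaborolane | CC1(C)OB(CC/C(C)=C/CCO[Si](C)(C)C(C)(C)C)OC1(C)C
A5 | alternative 2 | (6-methylhepta-1,5-dien-2-yl)lithium | [Li]C(=C)CCC=C(C)C
A6 | alternative 2 | tert-butyl{[(3E,7R,9Z)-13,13-dimethoxy-4,10-dimethyl-7-(6-methylhepta-1,5-dien-2-yl)trideca-3,9-dien-1-yl]oxy}dimethylsilane | C=C(CCC=C(C)C)[C@H](CC/C(C)=C/CCO[Si](C)(C)C(C)(C)C)C/C=C(/C)CCC(OC)OC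
A7 | alternative 3 | 1,3-dioxoisoindolin-2-yl (4R,6Z,10E,14E)-11-{[(tert-butyldimethylsilyl)oxy]methyl}-15-iodo-7-methyl-4-(6-methylhepta-1,5-dien-2-yl)hexadeca-6,10,14-trienoate | C=C(CCC=C(C)C)[C@H](CCC(=O)ON1C(=O)c2ccccc2C1=O)C/C=C(/C)CC/C=C(/CO[Si](C)(C)C(C)(C)C)CC/C=C(\C)I
A8 | alternative 3 | (1R,3Z,7E,11E)-8-{[(tert-butyldimethylsilyl)oxy]methyl}-4,12-dimethyl-1-(6-methylhepta-1,5-dien-2-yl)cyclotetradeca-3,7,11-triene (identical with 30) | C=C(CCC=C(C)C)[C@H]1C/C=C(/C)CC/C=C(/CO[Si](C)(C)C(C)(C)C)CC/C=C(\C)CC1
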